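## Analysis of the target

The target 34 is a ten-membered carbocycle. Its ring atoms are labelled C1(Me)=C2H, C3H(OH), C4H(iPr), C5H(O-aroyl), C6H2, C7(Me)=C8H, C9H2, C10H2, and these labels are kept for all intermediates. Both ring alkenes are trisubstituted and Z, that is, cis within the ring. C3, C4 and C5 form a contiguous triad, (3S,4S,5R) in this numbering; drawn along the ring chain, the isopropyl group is anti to both oxygens and the two oxygens are syn to each other. The sensitive groups are the allylic C3 alcohol, the free phenol, and the C5 aryl ester, which can migrate to the 1,3-related C3 hydroxyl under base. The synthesis is hard for three reasons: a ten-membered ring with two Z trisubstituted alkenes has to be closed, three adjacent stereocentres have to be set on it, and two secondary oxygens have to be told apart. The plan rests on the C3 carbinol. It lies between C2, which can be carried as an alkyne carbon, and C4, whose isopropyl group can be carried as isopropenyl. The C3–C4 bond with a hydroxyl on one side and a 2-propenyl branch on the other is the product pattern of a [2,3]-Wittig shift of a propargyl allyl ether.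

## Retrosynthetic reasoning

**34 from 33.** The phenol and the C3 hydroxyl are unmasked last and together. A buffered, acidic fluoride source removes both silyl groups of 33 without giving the C5 ester a chance to migrate to O3.

**33 from 28 and 31.** The C5–O acyl bond is cut. In 28 only O5 is free (O3 is silylated), so the acylation with acid 31 is unambiguous. Acid 31 is the phenol-silylated form of 29.

**28 from 26 through 27.** The C5 carbinol of 28 is traced back to its epimer 26 by an inversion. This follows from the key step. In the ring contraction the C5–H bond lies in the plane of the Z alkene and the new C3–C4 bond forms anti to the C5–O bond. The target needs the opposite relationship between C4 and C5. C5 is therefore carried as S, used as the controlling element, and inverted afterwards.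

**26 from 21 through 25, 24 and 23.** These are functional-group changes on the closed ring. The PMB ether at O5 is exchanged for a free hydroxyl after O3 is silylated. The isopropyl group comes from isopropenyl by hydrogenation of the least hindered alkene. The C1 methyl and the Z C1=C2 alkene come from the ring alkyne of 21 by syn addition of methyl and hydrogen, directed by the free C3 hydroxyl.

**21 from 19.** The C3–C4 bond is cut. This is the only bond whose formation leaves exactly a propargylic hydroxyl and an isopropenyl branch. Cutting it puts the ether oxygen and three allyl carbons back into the ring, so the ten-membered ring is traced to the 13-membered ether 19. The forward reaction must deprotonate C3 selectively, set C3 and C4 together, and use C5 to choose the alkene face.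

**19 from 18.** The ring C–O bond between the propargylic carbon and the ether oxygen is cut. It is the only heteroatom bond in the ring. Closing it is an alkoxide alkylation by a primary allylic chloride in a chain stiffened by an alkyne and two Z alkenes, so the entropic cost of ring formation is paid at ring size 13.

**18 from 13 through 17, 15 and 14.** The allylic chloride is traced to an enoate, and the C4=C bond is cut by a Z-selective olefination of aldehyde 13. The Z geometry matters because it fixes the C3/C4 relationship in the key step.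

**13 from 6 and 8 through 12, 11 and 10.** The C6–C7 bond is cut between an alkenyl anion derived from iodide 6 and the terminal carbon of epoxide 8. The C5 stereocentre thus comes from (R)-glycidol 7. The PMB group of 8 is moved from O4 to O5 through acetal 11, so it serves twice.

**6 from 1 and 2 through 5 and 4.** The C7=C8 bond is cut by an iodo-olefination of aldehyde 5. The C10–C1 bond is cut between the acetylide of 1 and oxetane 2, which supplies C8–C10.

## Alternatives that were turned down

**Alternative 1: two-carbon ring expansion.** The disconnection cuts C3–C4 and C5–C6. In the forward direction a ketene carrying C4 with its isopropyl group and a chlorine adds [2+2] to the silyl enol ether of an eight-membered trienyl system. Fluoride then opens the fused cyclobutanone by retro-aldol cleavage to the ten-membered chloro dione A1.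
- For it: it is by far the shortest way to the ring, and both Z alkenes come from the eight-membered ring without any olefination. On step count to the carbocycle it is stronger than the chosen route.
- Against it: A1 is racemic, and after dechlorination C4 sits between two carbonyls and is stereochemically labile. C3, C4 and C5 would all have to be set by reductions of a medium-ring 1,3-dione with enantio- and diastereocontrol, and the two resulting carbinols would still have to be told apart. The C5 ketone is also β,γ-unsaturated and can slip into conjugation.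
- Comparison: the chosen strategy is longer but takes its absolute configuration from a chiral-pool epoxide, sets two stereocentres in the ring-forming step, and keeps the two oxygens differentiated throughout.

**Alternative 2: ring-closing allylboration.** The disconnection cuts C5–C6. In the forward direction an open-chain C5 aldehyde reacts with a secondary allylic pinacol boronate at C8 of the same chain. C5–C6 forms, the alkene shifts to Z C7=C8, and the ring closes to A2, which is the same compound as 28 of the chosen route.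
- For it: it delivers the free C5 hydroxyl in the right configuration in the ring-forming step, so no inversion is needed. On this point it is stronger than the chosen route.
- Against it: the six-membered chair transition state has to form inside a ten-membered ring, the least favourable size for end-to-end closure. The aldehyde is α-branched at C4 and β-silyloxylated, so epimerisation and elimination threaten it. C3, C4 and the boron-bearing C8 all have to be built separately in the open chain, and the configuration at C8 is made only to be consumed.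
- Comparison: the chosen strategy closes the ring at size 13, contracts it by a precedented rearrangement, and makes C3 and C4 in that same step. Its price is the late inversion at C5.

**Alternative 3: sulfone alkylation at C9–C10.** The disconnection cuts C9–C10. In the forward direction a potassium amide base deprotonates an allylic phenyl sulfone at C9, and the carbanion displaces an allylic bromide at C10 to give A3. The sulfonyl group is removed afterwards.
- For it: the stereotriad is assembled in the open chain by dependable methods with C5 already correct, and sulfone alkylation is an established way to close ten-membered carbocycles. On stereochemical certainty of the triad it is as strong as or stronger than the chosen route.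
- Against it: the carbanion is allylic to C7=C8 and ambident, so the Z geometry and the site of alkylation are both at risk. Reductive removal of an allylic sulfone can move or isomerise the alkene. The Z allylic bromide can react by SN2′. The linear sequence to the open-chain precursor, with two different Z trisubstituted allylic termini, is long.
- Comparison: the chosen strategy never places a carbanion or radical next to C7=C8 and forms the medium ring by contraction, not by end-to-end closure.

Key step: step 14

## Route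

Assumption (remark on the chemistry): in the ring contraction the new C3–C4 bond is taken to form anti to the C5–O bond with C5–H in the plane of the Z alkene, as in open-chain (Z)-allyl ethers with an allylic C–O stereocentre. The C5 configuration of the precursor is chosen on that basis.

Step 1
Reactants: 1 tert-butyldimethyl(prop-2-yn-1-yloxy)silane; 2 oxetane
Product: 4 6-[(tert-butyldimethylsilyl)oxy]hex-4-yn-1-ol, via lithium acetylide 3 (not isolated)
Conditions: n-BuLi, THF, −78 °C; then 2, BF3·OEt2, −78 °C
Reagents that add atoms: none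
Why: BF3-promoted opening of oxetane by a lithium acetylide (known alkynylation of oxetanes) forms C10–C1 and delivers C8–C10 with a primary alcohol at C8 in one step.

Step 2
Reactants: 4 6-[(tert-butyldimethylsilyl)oxy]hex-4-yn-1-ol
Product: 5 6-[(tert-butyldimethylsilyl)oxy]hex-4-ynal
Conditions: Dess–Martin periodinane, NaHCO3, CH2Cl2, 0 °C to rt
Reagents that add atoms: none
Why: Dess–Martin oxidation of a primary alcohol to the aldehyde; the silyl ether and the alkyne are inert.

Step 3
Reactants: 5 6-[(tert-butyldimethylsilyl)oxy]hex-4-ynal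
Product: 6 tert-butyl{[(6Z)-7-iodooct-6-en-2-yn-1-yl]oxy}dimethylsilane
Conditions: EtPPh3I, n-BuLi, THF, rt; I2, −78 °C; NaN(SiMe3)2, −20 °C; then 5, −78 °C to rt
Reagents that add atoms: ethyltriphenylphosphonium iodide, CC[P+](c1ccccc1)(c1ccccc1)c1ccccc1.[I-]; iodine, II
Why: Wittig olefination with the α-iodo ylide (iodo-olefination of the Stork–Zhao type in its ethylidene form) is kinetically Z-selective and places iodine cis to the chain. Because the iodine is later replaced by C6 with retention, this step fixes the Z geometry of C7=C8.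

Step 4
Reactants: 7 (R)-glycidol
Product: 8 (2S)-2-{[(4-methoxyphenyl)methoxy]methyl}oxirane
Conditions: NaH, 4-methoxybenzyl chloride, n-Bu4NI (cat.), DMF, 0 °C to rt
Reagents that add atoms: 4-methoxybenzyl chloride, COc1ccc(CCl)cc1
Why: Williamson etherification of the primary alkoxide; the stereocentre is not touched and the descriptor changes from R to S only because the substituent priorities change.

Step 5
Reactants: 6 tert-butyl{[(6Z)-7-iodooct-6-en-2-yn-1-yl]oxy}dimethylsilane; 8 (2S)-2-{[(4-methoxyphenyl)methoxy]methyl}oxirane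
Product: 10 (2S,4Z)-10-[(tert-butyldimethylsilyl)oxy]-1-[(4-methoxyphenyl)methoxy]-4-methyldec-4-en-8-yn-2-ol, via alkenyllithium 9 (not isolated)
Conditions: t-BuLi (2 equiv), Et2O, −78 °C; then 8, BF3·OEt2, −78 °C
Reagents that add atoms: none
Why: Iodine–lithium exchange with retention of alkene geometry, then BF3-assisted opening of the terminal epoxide at its CH2 carbon forms C6–C7. C5 keeps its configuration, and the cold, short-lived alkenyllithium should not add to the remote alkyne.

Step 6
Reactants: 10 (2S,4Z)-10-[(tert-butyldimethylsilyl)oxy]-1-[(4-methoxyphenyl)methoxy]-4-methyldec-4-en-8-yn-2-ol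
Product: 11 (4S)-4-[(2Z)-8-[(tert-butyldimethylsilyl)oxy]-2-methyloct-2-en-6-yn-1-yl]-2-(4-methoxyphenyl)-1,3-dioxolane (both epimers at the acetal carbon)
Conditions: DDQ, 4 Å molecular sieves, CH2Cl2, 0 °C
Reagents that add atoms: none
Why: Oxidative acetalisation of a hydroxy PMB ether: without water, the oxocarbenium ion formed by DDQ is trapped by the neighbouring hydroxyl. The PMB group is thereby passed towards O5 without a separate protection.

Step 7
Reactants: 11 (4S)-4-[(2Z)-8-[(tert-butyldimethylsilyl)oxy]-2-methyloct-2-en-6-yn-1-yl]-2-(4-methoxyphenyl)-1,3-dioxolane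
Product: 12 (2S,4Z)-10-[(tert-butyldimethylsilyl)oxy]-2-[(4-methoxyphenyl)methoxy]-4-methyldec-4-en-8-yn-1-ol
Conditions: i-Bu2AlH, CH2Cl2, −78 to 0 °C
Reagents that add atoms: none
Why: Reductive opening of a 4-methoxybenzylidene acetal: aluminium binds the less hindered primary oxygen and its acetal C–O bond is cleaved, so the PMB ether stays on the secondary O5 and the primary alcohol is freed.

Step 8
Reactants: 12 (2S,4Z)-10-[(tert-butyldimethylsilyl)oxy]-2-[(4-methoxyphenyl)methoxy]-4-methyldec-4-en-8-yn-1-ol
Product: 13 (2S,4Z)-10-[(tert-butyldimethylsilyl)oxy]-2-[(4-methoxyphenyl)methoxy]-4-methyldec-4-en-8-ynal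
Conditions: Dess–Martin periodinane, NaHCO3, CH2Cl2, 0 °C; used crude
Reagents that add atoms: none
Why: Buffered Dess–Martin oxidation gives the α-alkoxy aldehyde without base strong enough to epimerise C5; the aldehyde is used at once.

Step 9
Reactants: 13 (2S,4Z)-10-[(tert-butyldimethylsilyl)oxy]-2-[(4-methoxyphenyl)methoxy]-4-methyldec-4-en-8-ynal
Product: 14 ethyl (2Z,4S,6Z)-12-[(tert-butyldimethylsilyl)oxy]-4-[(4-methoxyphenyl)methoxy]-2,6-dimethyldodeca-2,6-dien-10-ynoate
Conditions: ethyl 2-[bis(2,2,2-trifluoroethoxy)phosphoryl]propanoate, KN(SiMe3)2, 18-crown-6, THF, −78 °C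
Reagents that add atoms: ethyl 2-[bis(2,2,2-trifluoroethoxy)phosphoryl]propanoate, CCOC(=O)C(C)P(=O)(OCC(F)(F)F)OCC(F)(F)F
Why: Still–Gennari olefination: fast, irreversible elimination from the trifluoroethyl phosphonate adduct gives the Z trisubstituted enoate with the ester cis to C5. The cold, non-equilibrating conditions protect the C5 stereocentre.

Step 10
Reactants: 14 ethyl (2Z,4S,6Z)-12-[(tert-butyldimethylsilyl)oxy]-4-[(4-methoxyphenyl)methoxy]-2,6-dimethyldodeca-2,6-dien-10-ynoate
Product: 15 (2Z,4S,6Z)-12-[(tert-butyldimethylsilyl)oxy]-4-[(4-methoxyphenyl)methoxy]-2,6-dimethyldodeca-2,6-dien-10-yn-1-ol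
Conditions: i-Bu2AlH, CH2Cl2, −78 °C
Reagents that add atoms: none
Why: 1,2-Reduction of the enoate to the allylic alcohol; the alkene geometry is kept and the internal alkyne does not react at this temperature.

Step 11
Reactants: 15 (2Z,4S,6Z)-12-[(tert-butyldimethylsilyl)oxy]-4-[(4-methoxyphenyl)methoxy]-2,6-dimethyldodeca-2,6-dien-10-yn-1-ol
Product: 17 tert-butyl{[(6Z,9S,10Z)-12-chloro-9-[(4-methoxyphenyl)methoxy]-7,11-dimethyldodeca-6,10-dien-2-yn-1-yl]oxy}dimethylsilane, via allylic mesylate 16 (not isolated)
Conditions: MsCl, 2,4,6-collidine, LiCl, DMF, 0 °C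
Reagents that add atoms: lithium chloride, [Li+].[Cl-]
Why: Mesylation and SN2 displacement by chloride at the primary allylic carbon in one flask; direct substitution at the primary carbon gives no allylic transposition and keeps the Z geometry.

Step 12
Reactants: 17 tert-butyl{[(6Z,9S,10Z)-12-chloro-9-[(4-methoxyphenyl)methoxy]-7,11-dimethyldodeca-6,10-dien-2-yn-1-yl]oxy}dimethylsilane
Product: 18 (6Z,9S,10Z)-12-chloro-9-[(4-methoxyphenyl)methoxy]-7,11-dimethyldodeca-6,10-dien-2-yn-1-ol
Conditions: HF·pyridine, pyridine, THF, 0 °C to rt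
Reagents that add atoms: none
Why: Fluoride cleavage of the primary silyl ether under non-basic conditions of low nucleophilicity, which leave the allylic chloride and the PMB ether alone.

Step 13
Reactants: 18 (6Z,9S,10Z)-12-chloro-9-[(4-methoxyphenyl)methoxy]-7,11-dimethyldodeca-6,10-dien-2-yn-1-ol
Product: 19 (3Z,5S,7Z)-5-[(4-methoxyphenyl)methoxy]-3,7-dimethyl-1-oxacyclotrideca-3,7-dien-11-yne
Conditions: NaH, THF–DMF, slow addition to about 0.002 M, 40 °C
Reagents that add atoms: none
Why: Intramolecular Williamson etherification of the propargylic alkoxide with the primary allylic chloride, the established way to close 13-membered propargyl allyl ethers. The alkyne and the two Z alkenes restrict the chain, and high dilution suppresses oligomers.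

Step 14
Reactants: 19 (3Z,5S,7Z)-5-[(4-methoxyphenyl)methoxy]-3,7-dimethyl-1-oxacyclotrideca-3,7-dien-11-yne
Product: 21 (1R,6Z,9S,10S)-9-[(4-methoxyphenyl)methoxy]-7-methyl-10-(prop-1-en-2-yl)cyclodec-6-en-2-yn-1-ol, via lithiated ether 20 (not isolated)
Conditions: n-BuLi, THF, −78 to −30 °C; then aq. NH4Cl
Reagents that add atoms: none
Why: n-BuLi removes a proton from C3, the only carbon that is both propargylic and oxygen-bearing, to give 20; the carbanion bonds to C4 through a five-membered envelope while the allylic CH2–O bond breaks, a [2,3]-Wittig rearrangement of the kind known for 13-membered propargyl allyl ethers. The ring closes by contraction from 13 to 10 members: the ether oxygen and the three allyl carbons leave the ring and become the C3 hydroxyl and the C4 isopropenyl group, so no end-to-end closure of a ten-membered ring is needed. C3 and C4 are set together by the Z allylic alkene with the alkynyl arm exo on the envelope, the usual preference and the only arrangement in which the C1–C2 rod lies gauche to C5 and can be bridged by C6–C9; this places the hydroxyl and the isopropenyl group anti along the ring chain. The absolute sense comes from C5: allylic 1,3-strain in the Z alkene holds C5–H in the alkene plane, and C3 adds to the face anti to the C5–O bond, which is also the face from which C6 can reach C10, so (5S)-19 should give (3R,4S) in ring numbering. The step needs deprotonation at C3 in preference to the allylic OCH2 and the benzylic PMB position, which the much higher acidity of the propargylic α-oxy C–H at low temperature should secure. It also needs the [2,3] path to win over a [1,2] shift, which low temperature favours.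

Step 15
Reactants: 21 (1R,6Z,9S,10S)-9-[(4-methoxyphenyl)methoxy]-7-methyl-10-(prop-1-en-2-yl)cyclodec-6-en-2-yn-1-ol
Product: 23 (1S,2Z,6Z,9S,10S)-9-[(4-methoxyphenyl)methoxy]-3,7-dimethyl-10-(prop-1-en-2-yl)cyclodeca-2,6-dien-1-ol, via alkenylmagnesium bromide 22 (not isolated)
Conditions: MeMgBr (excess), Fe(acac)3 (cat.), THF, −78 to 0 °C; then aq. NH4Cl
Reagents that add atoms: methylmagnesium bromide, C[Mg]Br
Why: Alkoxide-directed, Fe(acac)3-catalysed carbomagnesiation of a propargylic alcohol delivers methyl to the alkyne carbon remote from the carbinol (C1) and the metal to C2 in a syn fashion. Protonation then gives the trisubstituted alkene, and syn addition across a ring alkyne leaves the two ring bonds cis, that is, Z C1=C2.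

Step 16
Reactants: 23 (1S,2Z,6Z,9S,10S)-9-[(4-methoxyphenyl)methoxy]-3,7-dimethyl-10-(prop-1-en-2-yl)cyclodeca-2,6-dien-1-ol
Product: 24 (1S,2Z,6Z,9S,10S)-9-[(4-methoxyphenyl)methoxy]-3,7-dimethyl-10-(propan-2-yl)cyclodeca-2,6-dien-1-ol
Conditions: H2 (1 atm), RhCl(PPh3)3 (cat.), benzene, rt
Reagents that add atoms: none
Why: Homogeneous hydrogenation with RhCl(PPh3)3 reduces the 1,1-disubstituted isopropenyl alkene much faster than the two trisubstituted ring alkenes and does not cleave the PMB ether.

Step 17
Reactants: 24 (1S,2Z,6Z,9S,10S)-9-[(4-methoxyphenyl)methoxy]-3,7-dimethyl-10-(propan-2-yl)cyclodeca-2,6-dien-1-ol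
Product: 25 tert-butyl{[(1S,2Z,6Z,9S,10R)-9-[(4-methoxyphenyl)methoxy]-3,7-dimethyl-10-(propan-2-yl)cyclodeca-2,6-dien-1-yl]oxy}dimethylsilane
Conditions: TBSOTf, 2,6-lutidine, CH2Cl2, −78 to 0 °C
Reagents that add atoms: tert-butyldimethylsilyl trifluoromethanesulfonate, CC(C)(C)[Si](C)(C)OS(=O)(=O)C(F)(F)F
Why: Silylation of a hindered secondary allylic alcohol with the silyl triflate; the descriptor at the isopropyl carbon changes only because of the new priorities.

Step 18
Reactants: 25 tert-butyl{[(1S,2Z,6Z,9S,10R)-9-[(4-methoxyphenyl)methoxy]-3,7-dimethyl-10-(propan-2-yl)cyclodeca-2,6-dien-1-yl]oxy}dimethylsilane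
Product: 26 (1S,3Z,7Z,9S,10R)-9-[(tert-butyldimethylsilyl)oxy]-3,7-dimethyl-10-(propan-2-yl)cyclodeca-3,7-dien-1-ol
Conditions: DDQ, CH2Cl2–pH 7 buffer, 0 °C
Reagents that add atoms: none
Why: Oxidative cleavage of the PMB ether by DDQ in the presence of water frees O5; the silyl ether and the alkenes are not affected under buffered conditions.

Step 19
Reactants: 26 (1S,3Z,7Z,9S,10R)-9-[(tert-butyldimethylsilyl)oxy]-3,7-dimethyl-10-(propan-2-yl)cyclodeca-3,7-dien-1-ol
Product: 27 (1R,3Z,7Z,9S,10R)-9-[(tert-butyldimethylsilyl)oxy]-3,7-dimethyl-10-(propan-2-yl)cyclodeca-3,7-dien-1-yl 4-nitrobenzoate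
Conditions: 4-nitrobenzoic acid, PPh3, DIAD, toluene, 0 °C to rt
Reagents that add atoms: 4-nitrobenzoic acid, OC(=O)c1ccc([N+](=O)[O-])cc1
Why: Mitsunobu reaction: the alkoxyphosphonium ion at C5 is displaced by the carboxylate in an SN2 step with inversion, turning (5S) into the (5R) configuration of the target. The strongly acidic nitrobenzoic acid is the usual partner for hindered secondary alcohols.

Step 20
Reactants: 27 (1R,3Z,7Z,9S,10R)-9-[(tert-butyldimethylsilyl)oxy]-3,7-dimethyl-10-(propan-2-yl)cyclodeca-3,7-dien-1-yl 4-nitrobenzoate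
Product: 28 (1R,3Z,7Z,9S,10R)-9-[(tert-butyldimethylsilyl)oxy]-3,7-dimethyl-10-(propan-2-yl)cyclodeca-3,7-dien-1-ol
Conditions: K2CO3, MeOH, rt
Reagents that add atoms: none
Why: Methanolysis of the electron-poor ester frees the inverted C5 alcohol; with O3 silylated there is no neighbouring hydroxyl to which the acyl group could move.

Step 21
Reactants: 29 4-hydroxybenzoic acid
Product: 31 4-[(tert-butyldimethylsilyl)oxy]benzoic acid, via silyl ester 30 (not isolated)
Conditions: TBSCl (2.5 equiv), imidazole, DMF, rt; then AcOH–THF–H2O, rt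
Reagents that add atoms: tert-butyldimethylsilyl chloride, CC(C)(C)[Si](C)(C)Cl
Why: Double silylation, then selective hydrolysis of the very labile silyl ester under mild acid, which leaves the aryl silyl ether in place.

Step 22
Reactants: 28 (1R,3Z,7Z,9S,10R)-9-[(tert-butyldimethylsilyl)oxy]-3,7-dimethyl-10-(propan-2-yl)cyclodeca-3,7-dien-1-ol; 31 4-[(tert-butyldimethylsilyl)oxy]benzoic acid
Product: 33 (1R,3Z,7Z,9S,10R)-9-[(tert-butyldimethylsilyl)oxy]-3,7-dimethyl-10-(propan-2-yl)cyclodeca-3,7-dien-1-yl 4-[(tert-butyldimethylsilyl)oxy]benzoate, via mixed anhydride 32 (not isolated)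
Conditions: 2,4,6-trichlorobenzoyl chloride, Et3N, THF, rt; then 28, 4-(dimethylamino)pyridine, toluene, rt to 50 °C
Reagents that add atoms: none
Why: Yamaguchi esterification: the mixed anhydride is opened by the pyridine catalyst at the less hindered aroyl carbonyl and the acylpyridinium ion acylates the hindered secondary alcohol with retention at C5.

Step 23
Reactants: 33 (1R,3Z,7Z,9S,10R)-9-[(tert-butyldimethylsilyl)oxy]-3,7-dimethyl-10-(propan-2-yl)cyclodeca-3,7-dien-1-yl 4-[(tert-butyldimethylsilyl)oxy]benzoate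
Product: 34 (1R,3Z,7Z,9S,10S)-9-hydroxy-3,7-dimethyl-10-(propan-2-yl)cyclodeca-3,7-dien-1-yl 4-hydroxybenzoate
Conditions: HF·pyridine, pyridine, THF, 0 °C to rt
Reagents that add atoms: none
Why: Fluoride removes the aryl and the allylic silyl ether in one operation; the buffered acidic medium avoids base-induced 1,3-migration of the ester from O5 to O3.

## Compound list

1 | tert-butyldimethyl(prop-2-yn-1-yloxy)silane | C#CCO[Si](C)(C)C(C)(C)C | starting material
2 | oxetane | C1COC1 | starting material
3 | {3-[(tert-butyldimethylsilyl)oxy]prop-1-yn-1-yl}lithium | [Li]C#CCO[Si](C)(C)C(C)(C)C | intermediate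
4 | 6-[(tert-butyldimethylsilyl)oxy]hex-4-yn-1-ol | OCCCC#CCO[Si](C)(C)C(C)(C)C | intermediate
5 | 6-[(tert-butyldimethylsilyl)oxy]hex-4-ynal | O=CCCC#CCO[Si](C)(C)C(C)(C)C | intermediate
6 | tert-butyl{[(6Z)-7-iodooct-6-en-2-yn-1-yl]oxy}dimethylsilane | C/C(I)=C/CCC#CCO[Si](C)(C)C(C)(C)C | intermediate
7 | (R)-glycidol, [(2R)-oxiran-2-yl]methanol | OC[C@@H]1CO1 | starting material
8 | (2S)-2-{[(4-methoxyphenyl)methoxy]methyl}oxirane | COc1ccc(COC[C@@H]2CO2)cc1 | intermediate
9 | {(2E)-8-[(tert-butyldimethylsilyl)oxy]oct-2-en-6-yn-2-yl}lithium (lithium cis to the chain) | C/C([Li])=C/CCC#CCO[Si](C)(C)C(C)(C)C | intermediate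
10 | (2S,4Z)-10-[(tert-butyldimethylsilyl)oxy]-1-[(4-methoxyphenyl)methoxy]-4-methyldec-4-en-8-yn-2-ol | COc1ccc(COC[C@@H](O)C/C(C)=C\CCC#CCO[Si](C)(C)C(C)(C)C)cc1 | intermediate
11 | (4S)-4-[(2Z)-8-[(tert-butyldimethylsilyl)oxy]-2-methyloct-2-en-6-yn-1-yl]-2-(4-methoxyphenyl)-1,3-dioxolane (both acetal epimers) | COc1ccc(C2OC[C@H](C/C(C)=C\CCC#CCO[Si](C)(C)C(C)(C)C)O2)cc1 | intermediate
12 | (2S,4Z)-10-[(tert-butyldimethylsilyl)oxy]-2-[(4-methoxyphenyl)methoxy]-4-methyldec-4-en-8-yn-1-ol | OC[C@@H](OCc1ccc(OC)cc1)C/C(C)=C\CCC#CCO[Si](C)(C)C(C)(C)C | intermediate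
13 | (2S,4Z)-10-[(tert-butyldimethylsilyl)oxy]-2-[(4-methoxyphenyl)methoxy]-4-methyldec-4-en-8-ynal | O=C[C@@H](OCc1ccc(OC)cc1)C/C(C)=C\CCC#CCO[Si](C)(C)C(C)(C)C | intermediate
14 | ethyl (2Z,4S,6Z)-12-[(tert-butyldimethylsilyl)oxy]-4-[(4-methoxyphenyl)methoxy]-2,6-dimethyldodeca-2,6-dien-10-ynoate | CCOC(=O)/C(C)=C\[C@@H](OCc1ccc(OC)cc1)C/C(C)=C\CCC#CCO[Si](C)(C)C(C)(C)C | intermediate
15 | (2Z,4S,6Z)-12-[(tert-butyldimethylsilyl)oxy]-4-[(4-methoxyphenyl)methoxy]-2,6-dimethyldodeca-2,6-dien-10-yn-1-ol | OC/C(C)=C\[C@@H](OCc1ccc(OC)cc1)C/C(C)=C\CCC#CCO[Si](C)(C)C(C)(C)C | intermediate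
16 | (2Z,4S,6Z)-12-[(tert-butyldimethylsilyl)oxy]-4-[(4-methoxyphenyl)methoxy]-2,6-dimethyldodeca-2,6-dien-10-yn-1-yl methanesulfonate | CS(=O)(=O)OC/C(C)=C\[C@@H](OCc1ccc(OC)cc1)C/C(C)=C\CCC#CCO[Si](C)(C)C(C)(C)C | intermediate
17 | tert-butyl{[(6Z,9S,10Z)-12-chloro-9-[(4-methoxyphenyl)methoxy]-7,11-dimethyldodeca-6,10-dien-2-yn-1-yl]oxy}dimethylsilane | ClC/C(C)=C\[C@@H](OCc1ccc(OC)cc1)C/C(C)=C\CCC#CCO[Si](C)(C)C(C)(C)C | intermediate
18 | (6Z,9S,10Z)-12-chloro-9-[(4-methoxyphenyl)methoxy]-7,11-dimethyldodeca-6,10-dien-2-yn-1-ol | ClC/C(C)=C\[C@@H](OCc1ccc(OC)cc1)C/C(C)=C\CCC#CCO | intermediate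
19 | (3Z,5S,7Z)-5-[(4-methoxyphenyl)methoxy]-3,7-dimethyl-1-oxacyclotrideca-3,7-dien-11-yne | C1C#CCC/C=C(/C)C[C@H](OCc2ccc(OC)cc2)/C=C(/C)CO1 | intermediate
20 | 13-lithio derivative of 19 (lithium on the propargylic OCH carbon, C3 of the ring numbering) | [Li]C1C#CCC/C=C(/C)C[C@H](OCc2ccc(OC)cc2)/C=C(/C)CO1 | intermediate
21 | (1R,6Z,9S,10S)-9-[(4-methoxyphenyl)methoxy]-7-methyl-10-(prop-1-en-2-yl)cyclodec-6-en-2-yn-1-ol | C1#C[C@H](O)[C@H](C(C)=C)[C@@H](OCc2ccc(OC)cc2)C/C(C)=C\CC1 | intermediate
22 | bromomagnesium alkoxide of the C2-alkenylmagnesium bromide formed from 21 (methyl and magnesium cis) | C/C1=C(\[Mg]Br)[C@H](O[Mg]Br)[C@H](C(C)=C)[C@@H](OCc2ccc(OC)cc2)C/C(C)=C\CC1 | intermediate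
23 | (1S,2Z,6Z,9S,10S)-9-[(4-methoxyphenyl)methoxy]-3,7-dimethyl-10-(prop-1-en-2-yl)cyclodeca-2,6-dien-1-ol | C/C1=C/[C@H](O)[C@H](C(C)=C)[C@@H](OCc2ccc(OC)cc2)C/C(C)=C\CC1 | intermediate
24 | (1S,2Z,6Z,9S,10S)-9-[(4-methoxyphenyl)methoxy]-3,7-dimethyl-10-(propan-2-yl)cyclodeca-2,6-dien-1-ol | C/C1=C/[C@H](O)[C@H](C(C)C)[C@@H](OCc2ccc(OC)cc2)C/C(C)=C\CC1 | intermediate
25 | tert-butyl{[(1S,2Z,6Z,9S,10R)-9-[(4-methoxyphenyl)methoxy]-3,7-dimethyl-10-(propan-2-yl)cyclodeca-2,6-dien-1-yl]oxy}dimethylsilane | C/C1=C/[C@H](O[Si](C)(C)C(C)(C)C)[C@H](C(C)C)[C@@H](OCc2ccc(OC)cc2)C/C(C)=C\CC1 | intermediate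
26 | (1S,3Z,7Z,9S,10R)-9-[(tert-butyldimethylsilyl)oxy]-3,7-dimethyl-10-(propan-2-yl)cyclodeca-3,7-dien-1-ol | C/C1=C/[C@H](O[Si](C)(C)C(C)(C)C)[C@H](C(C)C)[C@@H](O)C/C(C)=C\CC1 | intermediate
27 | (1R,3Z,7Z,9S,10R)-9-[(tert-butyldimethylsilyl)oxy]-3,7-dimethyl-10-(propan-2-yl)cyclodeca-3,7-dien-1-yl 4-nitrobenzoate | C/C1=C/[C@H](O[Si](C)(C)C(C)(C)C)[C@H](C(C)C)[C@H](OC(=O)c2ccc([N+](=O)[O-])cc2)C/C(C)=C\CC1 | intermediate
28 | (1R,3Z,7Z,9S,10R)-9-[(tert-butyldimethylsilyl)oxy]-3,7-dimethyl-10-(propan-2-yl)cyclodeca-3,7-dien-1-ol | C/C1=C/[C@H](O[Si](C)(C)C(C)(C)C)[C@H](C(C)C)[C@H](O)C/C(C)=C\CC1 | intermediate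
29 | 4-hydroxybenzoic acid | OC(=O)c1ccc(O)cc1 | starting material
30 | tert-butyldimethylsilyl 4-[(tert-butyldimethylsilyl)oxy]benzoate | CC(C)(C)[Si](C)(C)OC(=O)c1ccc(O[Si](C)(C)C(C)(C)C)cc1 | intermediate
31 | 4-[(tert-butyldimethylsilyl)oxy]benzoic acid | CC(C)(C)[Si](C)(C)Oc1ccc(C(=O)O)cc1 | intermediate
32 | 4-[(tert-butyldimethylsilyl)oxy]benzoic 2,4,6-trichlorobenzoic anhydride | CC(C)(C)[Si](C)(C)Oc1ccc(C(=O)OC(=O)c2c(Cl)cc(Cl)cc2Cl)cc1 | intermediate
33 | (1R,3Z,7Z,9S,10R)-9-[(tert-butyldimethylsilyl)oxy]-3,7-dimethyl-10-(propan-2-yl)cyclodeca-3,7-dien-1-yl 4-[(tert-butyldimethylsilyl)oxy]benzoate | C/C1=C/[C@H](O[Si](C)(C)C(C)(C)C)[C@H](C(C)C)[C@H](OC(=O)c2ccc(O[Si](C)(C)C(C)(C)C)cc2)C/C(C)=C\CC1 | intermediate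
34 | (1R,3Z,7Z,9S,10S)-9-hydroxy-3,7-dimethyl-10-(propan-2-yl)cyclodeca-3,7-dien-1-yl 4-hydroxybenzoate | C/C1=C/[C@H](O)[C@H](C(C)C)[C@H](OC(=O)c2ccc(O)cc2)C/C(C)=C\CC1 | target

## Step count and least certain steps

Total: 23 steps. Longest linear sequence: 21 steps (steps 1–3, 5–20, 22 and 23); steps 4 and 21 are side branches.

**Step 14 (key step).** The most likely failure is facial selectivity that is low or runs in the opposite sense, because the choice of face rests on a conformational argument for a 13-membered transition state; some [1,2] shift may also compete. The fallback runs the C5-epimeric series, in which addition syn to the ether oxygen gives the final C5 configuration directly and the inversion is dropped. It sets out from 6. Alkenyllithium 9 opens the (2R)-epoxide F1, the enantiomer of 8, made from the enantiomer of 7 as in step 4, to give the (2R)-alcohol F2. The operations of steps 6 to 13 then give the (4R)-acetal F3, the primary alcohol F4, the aldehyde F5, the (4R)-enoate F6, the allylic alcohol F7, its mesylate F8, the allylic chloride F9, the chloro alcohol F10 and the (5R)-macrocyclic ether F11. Lithiation to F12 and ring contraction would give the (9R)-ynol F13. Methylmagnesiation through the alkenylmagnesium species F14 gives the dienol F15, hydrogenation the isopropyl dienol F16, and silylation the silyl ether F17. DDQ cleavage of the PMB ether of F17 gives 28, where the route is rejoined; steps 19 and 20 are then not needed.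

**Step 15.** The ring alkyne may react sluggishly, or the methyl group may be delivered with poor regiocontrol, because directed carbomagnesiation has to work on a hindered secondary carbinol inside a medium ring. The fallback sets out from 21. Copper-catalysed formal hydroboration (CuCl, a bisphosphine, NaOt-Bu, bis(pinacolato)diboron, MeOH) adds boron and hydrogen syn across the alkyne, with boron on the carbon remote from the propargylic oxygen, to give the alkenyl boronate F18. Suzuki–Miyaura coupling of F18 with methyl iodide (PdCl2(dppf), K3PO4) then gives 23.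

**Step 19.** The SN2 displacement at C5 may be outrun by elimination towards the C5=C6–C7=C8 diene, or by acyl transfer with retention, because C5 is a ring carbon next to the isopropyl-bearing C4. The fallback sets out from 26. Dess–Martin oxidation gives the ketone F19. Reduction under control of (S)-2-methyl-CBS-oxazaborolidine with BH3·SMe2, in which the branched C4 side acts as the large group, should give the (1R) alcohol 28.

**Step 13.** Oligomerisation may compete with the 13-membered closure, or the chloride may be attacked at the far end of the allyl unit (SN2′) with loss of regio- and geometric integrity. The fallback reverses the roles of the two ends and sets out from 14. Fluoride removes the silyl group to give the propargylic alcohol F20, CBr4 and PPh3 convert it into the propargylic bromide F21, and i-Bu2AlH at −78 °C reduces the ester to the bromo allylic alcohol F22. NaH under high dilution then closes the ether 19 from the allylic alkoxide and a propargylic bromide, which has no SN2′ path on the allyl unit.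

**Step 3.** The iodo-olefination may give modest conversion and incomplete Z selectivity, because the iodo ylide is unstable and partly loses iodine. The fallback sets out from 5. CBr4 and PPh3 give the dibromoalkene F23. Palladium-catalysed monomethylation with MeZnCl and PdCl2(DPEphos), which is selective for the bromine trans to the chain, gives the (Z)-alkenyl bromide F24. Bromine–lithium exchange with t-BuLi gives alkenyllithium 9, and the route continues with step 5 to 10.

## Further compounds

F1 | step 14 | (2R)-2-{[(4-methoxyphenyl)methoxy]methyl}oxirane | COc1ccc(COC[C@H]2CO2)cc1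
F2 | step 14 | (2R,4Z)-10-[(tert-butyldimethylsilyl)oxy]-1-[(4-methoxyphenyl)methoxy]-4-methyldec-4-en-8-yn-2-ol | COc1ccc(COC[C@H](O)C/C(C)=C\CCC#CCO[Si](C)(C)C(C)(C)C)cc1
F3 | step 14 | (4R)-4-[(2Z)-8-[(tert-butyldimethylsilyl)oxy]-2-methyloct-2-en-6-yn-1-yl]-2-(4-methoxyphenyl)-1,3-dioxolane | COc1ccc(C2OC[C@@H](C/C(C)=C\CCC#CCO[Si](C)(C)C(C)(C)C)O2)cc1
F4 | step 14 | (2R,4Z)-10-[(tert-butyldimethylsilyl)oxy]-2-[(4-methoxyphenyl)methoxy]-4-methyldec-4-en-8-yn-1-ol | OC[C@H](OCc1ccc(OC)cc1)C/C(C)=C\CCC#CCO[Si](C)(C)C(C)(C)C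
F5 | step 14 | (2R,4Z)-10-[(tert-butyldimethylsilyl)oxy]-2-[(4-methoxyphenyl)methoxy]-4-methyldec-4-en-8-ynal | O=C[C@H](OCc1ccc(OC)cc1)C/C(C)=C\CCC#CCO[Si](C)(C)C(C)(C)C
F6 | step 14 | ethyl (2Z,4R,6Z)-12-[(tert-butyldimethylsilyl)oxy]-4-[(4-methoxyphenyl)methoxy]-2,6-dimethyldodeca-2,6-dien-10-ynoate | CCOC(=O)/C(C)=C\[C@H](OCc1ccc(OC)cc1)C/C(C)=C\CCC#CCO[Si](C)(C)C(C)(C)C
F7 | step 14 | (2Z,4R,6Z)-12-[(tert-butyldimethylsilyl)oxy]-4-[(4-methoxyphenyl)methoxy]-2,6-dimethyldodeca-2,6-dien-10-yn-1-ol | OC/C(C)=C\[C@H](OCc1ccc(OC)cc1)C/C(C)=C\CCC#CCO[Si](C)(C)C(C)(C)C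
F8 | step 14 | (2Z,4R,6Z)-12-[(tert-butyldimethylsilyl)oxy]-4-[(4-methoxyphenyl)methoxy]-2,6-dimethyldodeca-2,6-dien-10-yn-1-yl methanesulfonate | CS(=O)(=O)OC/C(C)=C\[C@H](OCc1ccc(OC)cc1)C/C(C)=C\CCC#CCO[Si](C)(C)C(C)(C)C
F9 | step 14 | tert-butyl{[(6Z,9R,10Z)-12-chloro-9-[(4-methoxyphenyl)methoxy]-7,11-dimethyldodeca-6,10-dien-2-yn-1-yl]oxy}dimethylsilane | ClC/C(C)=C\[C@H](OCc1ccc(OC)cc1)C/C(C)=C\CCC#CCO[Si](C)(C)C(C)(C)C
F10 | step 14 | (6Z,9R,10Z)-12-chloro-9-[(4-methoxyphenyl)methoxy]-7,11-dimethyldodeca-6,10-dien-2-yn-1-ol | ClC/C(C)=C\[C@H](OCc1ccc(OC)cc1)C/C(C)=C\CCC#CCO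
F11 | step 14 | (3Z,5R,7Z)-5-[(4-methoxyphenyl)methoxy]-3,7-dimethyl-1-oxacyclotrideca-3,7-dien-11-yne | C1C#CCC/C=C(/C)C[C@@H](OCc2ccc(OC)cc2)/C=C(/C)CO1
F12 | step 14 | 13-lithio derivative of F11 | [Li]C1C#CCC/C=C(/C)C[C@@H](OCc2ccc(OC)cc2)/C=C(/C)CO1
F13 | step 14 | (1R,6Z,9R,10S)-9-[(4-methoxyphenyl)methoxy]-7-methyl-10-(prop-1-en-2-yl)cyclodec-6-en-2-yn-1-ol | C1#C[C@H](O)[C@H](C(C)=C)[C@H](OCc2ccc(OC)cc2)C/C(C)=C\CC1
F14 | step 14 | bromomagnesium alkoxide of the C2-alkenylmagnesium bromide formed from F13 | C/C1=C(\[Mg]Br)[C@H](O[Mg]Br)[C@H](C(C)=C)[C@H](OCc2ccc(OC)cc2)C/C(C)=C\CC1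
F15 | step 14 | (1S,2Z,6Z,9R,10S)-9-[(4-methoxyphenyl)methoxy]-3,7-dimethyl-10-(prop-1-en-2-yl)cyclodeca-2,6-dien-1-ol | C/C1=C/[C@H](O)[C@H](C(C)=C)[C@H](OCc2ccc(OC)cc2)C/C(C)=C\CC1
F16 | step 14 | (1S,2Z,6Z,9R,10S)-9-[(4-methoxyphenyl)methoxy]-3,7-dimethyl-10-(propan-2-yl)cyclodeca-2,6-dien-1-ol | C/C1=C/[C@H](O)[C@H](C(C)C)[C@H](OCc2ccc(OC)cc2)C/C(C)=C\CC1
F17 | step 14 | tert-butyl{[(1S,2Z,6Z,9R,10R)-9-[(4-methoxyphenyl)methoxy]-3,7-dimethyl-10-(propan-2-yl)cyclodeca-2,6-dien-1-yl]oxy}dimethylsilane | C/C1=C/[C@H](O[Si](C)(C)C(C)(C)C)[C@H](C(C)C)[C@H](OCc2ccc(OC)cc2)C/C(C)=C\CC1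
F18 | step 15 | (1S,2Z,6Z,9S,10S)-9-[(4-methoxyphenyl)methoxy]-7-methyl-10-(prop-1-en-2-yl)-3-(4,4,5,5-tetramethyl-1,3,2-dioxaborolan-2-yl)cyclodeca-2,6-dien-1-ol | CC1(C)OB(OC1(C)C)/C1=C/[C@H](O)[C@H](C(C)=C)[C@@H](OCc2ccc(OC)cc2)C/C(C)=C\CC1
F19 | step 19 | (3Z,7Z,9S,10S)-9-[(tert-butyldimethylsilyl)oxy]-3,7-dimethyl-10-(propan-2-yl)cyclodeca-3,7-dien-1-one | C/C1=C/[C@H](O[Si](C)(C)C(C)(C)C)[C@H](C(C)C)C(=O)C/C(C)=C\CC1
F20 | step 13 | ethyl (2Z,4S,6Z)-12-hydroxy-4-[(4-methoxyphenyl)methoxy]-2,6-dimethyldodeca-2,6-dien-10-ynoate | CCOC(=O)/C(C)=C\[C@@H](OCc1ccc(OC)cc1)C/C(C)=C\CCC#CCO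
F21 | step 13 | ethyl (2Z,4S,6Z)-12-bromo-4-[(4-methoxyphenyl)methoxy]-2,6-dimethyldodeca-2,6-dien-10-ynoate | CCOC(=O)/C(C)=C\[C@@H](OCc1ccc(OC)cc1)C/C(C)=C\CCC#CCBr
F22 | step 13 | (2Z,4S,6Z)-12-bromo-4-[(4-methoxyphenyl)methoxy]-2,6-dimethyldodeca-2,6-dien-10-yn-1-ol | OC/C(C)=C\[C@@H](OCc1ccc(OC)cc1)C/C(C)=C\CCC#CCBr
F23 | step 3 | tert-butyl[(7,7-dibromohept-6-en-2-yn-1-yl)oxy]dimethylsilane | BrC(Br)=CCCC#CCO[Si](C)(C)C(C)(C)C
F24 | step 3 | tert-butyl{[(6Z)-7-bromooct-6-en-2-yn-1-yl]oxy}dimethylsilane | C/C(Br)=C/CCC#CCO[Si](C)(C)C(C)(C)C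
A1 | alternative 1 | (4Z,8Z)-2-chloro-5,9-dimethyl-2-(propan-2-yl)cyclodeca-4,8-diene-1,3-dione | C/C1=C/C(=O)C(Cl)(C(C)C)C(=O)C/C(C)=C\CC1
A2 | alternative 2 | (1R,3Z,7Z,9S,10R)-9-[(tert-butyldimethylsilyl)oxy]-3,7-dimethyl-10-(propan-2-yl)cyclodeca-3,7-dien-1-ol | C/C1=C/[C@H](O[Si](C)(C)C(C)(C)C)[C@H](C(C)C)[C@H](O)C/C(C)=C\CC1
A3 | alternative 3 | tert-butyl{[(1S,2Z,6Z,9R,10R)-5-(benzenesulfonyl)-9-[(4-methoxyphenyl)methoxy]-3,7-dimethyl-10-(propan-2-yl)cyclodeca-2,6-dien-1-yl]oxy}dimethylsilane (either configuration at the sulfonyl carbon) | C/C1=C/[C@H](O[Si](C)(C)C(C)(C)C)[C@H](C(C)C)[C@H](OCc2ccc(OC)cc2)C/C(C)=C\C(S(=O)(=O)c3ccccc3)C1
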